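The C ring of flavanone unit I is disconnected at O1–C2 and C4–C3, the two bonds that flank the C2–C3 edge carrying the catechol ring (on C2) and C8'' of the taxifolin unit (on C3). Unit I then falls apart into a salicylaldehyde (O1, C8a, C4a, C4) and the triple bond of a diarylalkyne built on commercial (2R,3R)-taxifolin, which brings C2'' and C3''. In one flask, Rh-catalysed alkyne hydroacylation forms C4–C3 and a catalyst-controlled oxa-Michael addition forms O1–C2, closing the ring and setting C2 and C3. The precursors are an 8-(arylethynyl)tetra-O-benzyltaxifolin and 2,4-bis(benzyloxy)-6-hydroxybenzaldehyde.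

Key step: step 6

Assumption: the quinine-derived thiourea of step 6 is taken to favour the 2R face of the enone; should it favour 2S, its quinidine-derived pseudo-enantiomer takes its place with nothing else changed.

**Step 1**
Reactants: 1 (+)-taxifolin, (2R,3R)-2-(3,4-dihydroxyphenyl)-3,5,7-trihydroxychroman-4-one
Product: 2 (2R,3R)-5,7,3',4'-tetra-O-benzyltaxifolin
Conditions: BnBr (4.5 equiv), K2CO3, DMF, 0 °C to rt, Ar
Reagents that add atoms: benzyl bromide, BrCc1ccccc1
Why: Williamson ether synthesis on the four phenols, while the much less acidic aliphatic 3-OH stays free and the mild base, low temperature and inert gas are chosen to keep the C ring closed so that C2 and C3 are not touched.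

**Step 2**
Reactants: 2 (2R,3R)-5,7,3',4'-tetra-O-benzyltaxifolin
Product: 3 (2R,3R)-8-iodo-5,7,3',4'-tetra-O-benzyltaxifolin
Conditions: NIS (1.05 equiv), TFA (10 mol %), CH2Cl2/MeCN, 0 °C
Reagents that add atoms: N-iodosuccinimide, O=C1CCC(=O)N1I
Why: Electrophilic aromatic iodination, expected at C8 (ortho to O1 and 7-OBn, para to 5-OBn) before C6, which lies between two benzyloxy groups, and before the less activated B ring.

**Step 3**
Reactants: 4 3,4-bis(benzyloxy)benzaldehyde
Product: 5 1,2-bis(benzyloxy)-4-ethynylbenzene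
Conditions: Ohira–Bestmann reagent, K2CO3, MeOH/THF, rt
Reagents that add atoms: dimethyl (1-diazo-2-oxopropyl)phosphonate, COP(=O)(OC)C(=[N+]=[N-])C(C)=O
Why: Seyferth–Gilbert homologation in the Ohira–Bestmann form converts the aryl aldehyde into the terminal alkyne under mild base that leaves the benzyl ethers alone.

**Step 4**
Reactants: 3 (2R,3R)-8-iodo-5,7,3',4'-tetra-O-benzyltaxifolin; 5 1,2-bis(benzyloxy)-4-ethynylbenzene
Product: 6 (2R,3R)-8-{[3,4-bis(benzyloxy)phenyl]ethynyl}-5,7,3',4'-tetra-O-benzyltaxifolin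
Conditions: Pd(PPh3)2Cl2 (5 mol %), CuI (10 mol %), Et3N, DMF, 50 °C
Reagents that add atoms: none
Why: Sonogashira coupling at the only carbon–iodine bond; the ketone and the secondary alcohol are inert to Pd/Cu/amine, and with O7 benzylated no cyclisation to a benzofuran can follow.

**Step 5**
Reactants: 7 2,4,6-trihydroxybenzaldehyde
Product: 8 2,4-bis(benzyloxy)-6-hydroxybenzaldehyde
Conditions: BnBr (2.1 equiv), K2CO3, DMF, 0 °C to rt
Reagents that add atoms: benzyl bromide, BrCc1ccccc1
Why: Williamson ether synthesis with limited benzyl bromide alkylates the 4-OH and one ortho-OH, while the remaining ortho-OH, hydrogen-bonded to the formyl group, should resist the third alkylation.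

**Step 6**
Reactants: 6 (2R,3R)-8-{[3,4-bis(benzyloxy)phenyl]ethynyl}-5,7,3',4'-tetra-O-benzyltaxifolin; 8 2,4-bis(benzyloxy)-6-hydroxybenzaldehyde
Product: 10 (2R,3S,2''R,3''R)-octa-O-benzylmanniflavanone, via hydroxychalcone 9 (not isolated)
Conditions: [Rh(cod)OMe]2 (5 mol %), dppf (10 mol %), PhMe, 80 °C; then 25 °C, quinine-derived 3,5-bis(trifluoromethyl)phenyl thiourea (20 mol %)
Reagents that add atoms: none
Why: Rh(I) bound to the phenoxide of 8 inserts into the formyl C–H bond (a five-membered acyl-Rh-H chelate that holds back decarbonylation), alkyne 6 inserts syn into Rh–H, and C–C reductive elimination forms C4–C3 to give the (E)-2'-hydroxy-α-arylchalcone 9; the amine-thiourea then delivers the phenol oxygen to the β-carbon and closes O1–C2. The closest known reaction is the tandem Rh-catalysed hydroacylation/oxa-Michael addition of salicylaldehydes with internal alkynes to trans-2,3-disubstituted chroman-4-ones, combined here with the amine-thiourea-catalysed asymmetric oxa-Michael closure of 2'-hydroxychalcone-type enones. The one new ring closes in a 6-endo-trig oxa-Michael mode. C2 is set by the catalyst, whose thiourea binds the enone carbonyl while the quinuclidine guides the phenol to one enone face (2R wanted), and C3 is set by protonation of the resulting enolate under equilibrating conditions so that the two aryl groups end up trans-diequatorial (3S); C2'' and C3'' are not touched. The step needs the acyl group to go to the alkyne carbon next to the taxifolin A ring, which is expected from the ortho-directing effect known for metal hydride additions to ortho-substituted diarylalkynes (metal on the carbon next to the ortho-substituted ring, here one with two ortho oxygens), and it needs chemoselectivity for the aldehyde C–H bond, which the free ortho-hydroxyl of 8 secures by chelation.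

**Step 7**
Reactants: 10 (2R,3S,2''R,3''R)-octa-O-benzylmanniflavanone
Product: 11 manniflavanone
Conditions: H2 (1 atm), Pd(OH)2/C, EtOAc/MeOH, rt
Reagents that add atoms: none
Why: Catalytic hydrogenolysis of the eight aryl benzyl ethers under neutral conditions, which should leave the base-sensitive C2/C3 and C2''/C3'' centres and the slower-reacting cyclic benzylic C2–O1 ethers intact.

**Compound list**
1 | (+)-taxifolin, (2R,3R)-2-(3,4-dihydroxyphenyl)-3,5,7-trihydroxychroman-4-one | O=C1c2c(O)cc(O)cc2O[C@H](c2ccc(O)c(O)c2)[C@H]1O | starting material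
2 | (2R,3R)-5,7-bis(benzyloxy)-2-[3,4-bis(benzyloxy)phenyl]-3-hydroxychroman-4-one (5,7,3',4'-tetra-O-benzyltaxifolin) | O=C1c2c(OCc3ccccc3)cc(OCc3ccccc3)cc2O[C@H](c2ccc(OCc3ccccc3)c(OCc3ccccc3)c2)[C@H]1O | intermediate
3 | (2R,3R)-5,7-bis(benzyloxy)-2-[3,4-bis(benzyloxy)phenyl]-3-hydroxy-8-iodochroman-4-one | O=C1c2c(OCc3ccccc3)cc(OCc3ccccc3)c(I)c2O[C@H](c2ccc(OCc3ccccc3)c(OCc3ccccc3)c2)[C@H]1O | intermediate
4 | 3,4-bis(benzyloxy)benzaldehyde | O=Cc1ccc(OCc2ccccc2)c(OCc2ccccc2)c1 | starting material
5 | 1,2-bis(benzyloxy)-4-ethynylbenzene | C#Cc1ccc(OCc2ccccc2)c(OCc2ccccc2)c1 | intermediate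
6 | (2R,3R)-5,7-bis(benzyloxy)-2-[3,4-bis(benzyloxy)phenyl]-8-{[3,4-bis(benzyloxy)phenyl]ethynyl}-3-hydroxychroman-4-one | O=C1c2c(OCc3ccccc3)cc(OCc3ccccc3)c(C#Cc3ccc(OCc4ccccc4)c(OCc4ccccc4)c3)c2O[C@H](c2ccc(OCc3ccccc3)c(OCc3ccccc3)c2)[C@H]1O | intermediate
7 | 2,4,6-trihydroxybenzaldehyde | O=Cc1c(O)cc(O)cc1O | starting material
8 | 2,4-bis(benzyloxy)-6-hydroxybenzaldehyde | O=Cc1c(O)cc(OCc2ccccc2)cc1OCc1ccccc1 | intermediate
9 | (2R,3R)-5,7-bis(benzyloxy)-8-{(E)-1-[2,4-bis(benzyloxy)-6-hydroxybenzoyl]-2-[3,4-bis(benzyloxy)phenyl]vinyl}-2-[3,4-bis(benzyloxy)phenyl]-3-hydroxychroman-4-one (hydroxychalcone, not isolated) | O=C(c1c(O)cc(OCc2ccccc2)cc1OCc1ccccc1)/C(=C/c1ccc(OCc2ccccc2)c(OCc2ccccc2)c1)c1c(OCc2ccccc2)cc(OCc2ccccc2)c2c1O[C@H](c1ccc(OCc3ccccc3)c(OCc3ccccc3)c1)[C@@H](O)C2=O | intermediate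
10 | (2R,3S,2''R,3''R)-5,7,3',4',5'',7'',3''',4'''-octa-O-benzylmanniflavanone (3''-OH free) | O=C1c2c(OCc3ccccc3)cc(OCc3ccccc3)c([C@@H]3C(=O)c4c(OCc5ccccc5)cc(OCc5ccccc5)cc4O[C@H]3c3ccc(OCc4ccccc4)c(OCc4ccccc4)c3)c2O[C@H](c2ccc(OCc3ccccc3)c(OCc3ccccc3)c2)[C@H]1O | intermediate
11 | manniflavanone, (2R,3S,2''R,3''R) | O=C1c2c(O)cc(O)c([C@@H]3C(=O)c4c(O)cc(O)cc4O[C@H]3c3ccc(O)c(O)c3)c2O[C@H](c2ccc(O)c(O)c2)[C@H]1O | target

Total step count: 7. Longest linear sequence: 5 steps (steps 1, 2, 4, 6, 7).

**Steps most likely to fail**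

Step 6. Hydride insertion may place rhodium on the less hindered alkyne carbon, so that the acyl group is delivered next to the catechol ring instead of next to the taxifolin A ring. The ring closure may also proceed with poor facial selectivity, or start without the chiral catalyst while the flask is still warm. Fallback (sets out from 6 and 8, comes back at 10): Pd-catalysed hydrostannation of 6 (Bu3SnH, PdCl2(PPh3)2, THF, rt), in which tin is known to go to the alkyne carbon next to an ortho-substituted ring, should give the (E)-vinylstannane F1. In parallel, 8 is acetylated (Ac2O, pyridine) to the aryl acetate F2, oxidised by Pinnick oxidation (NaClO2, NaH2PO4, 2-methyl-2-butene) to the acid F3, and converted ((COCl)2, DMF cat.) into the acid chloride F4. Stille acylation of F1 with F4 (Pd2(dba)3, tri(2-furyl)phosphine, CuI, PhMe, 60 °C) should give the O-acetyl enone F5 with retention of alkene geometry. Mild methanolysis of the aryl acetate (NH4OAc, MeOH/H2O) then frees 9, which is closed to 10 with the same thiourea catalyst.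

Step 2. Iodination may also take place at C6 or on the B ring, and the regioisomers may not separate. Fallback (sets out from 4, comes back at 3): the purchased 1-[2,4-bis(benzyloxy)-6-hydroxyphenyl]ethanone F6 is iodinated (NIS, TFA cat., MeCN) at C3, ortho to the free phenol and less hindered than C5, to give the iodoketone F7; at this stage regioisomers are simple to separate and assign. The phenol is capped (MOMCl, iPr2NEt, CH2Cl2) to give the MOM ether F8. Claisen–Schmidt condensation with 4 (KOH, EtOH) should give the (E)-chalcone F9. Juliá–Colonna epoxidation (poly-L-leucine, urea–H2O2, DBU, THF) should give the (2R,3S)-epoxide F10. Acid (HCl, MeOH/THF) then removes the MOM group and lets the phenol open the epoxide at the benzylic carbon with inversion, which should give 3 with the iodine fixed at C8 by the way the ring is built.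

Step 7. Cleavage of eight benzyl ethers may be slow and incomplete, while the benzylic C2–O1 bonds of the two C rings begin to undergo hydrogenolysis (ring opening to dihydrochalcones). Fallback (sets out from 10, comes back at 11): non-reductive Lewis-acid debenzylation with BCl3 and pentamethylbenzene as cation scavenger (CH2Cl2, −78 °C, then MeOH quench) converts 10 directly into 11 without new intermediates.

**Further compounds**
F1 | step 6 | (2R,3R)-5,7-bis(benzyloxy)-2-[3,4-bis(benzyloxy)phenyl]-8-{(E)-2-[3,4-bis(benzyloxy)phenyl]-1-(tributylstannyl)vinyl}-3-hydroxychroman-4-one | CCCC[Sn](CCCC)(CCCC)/C(=C/c1ccc(OCc2ccccc2)c(OCc2ccccc2)c1)c1c(OCc2ccccc2)cc(OCc2ccccc2)c2c1O[C@H](c1ccc(OCc3ccccc3)c(OCc3ccccc3)c1)[C@@H](O)C2=O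
F2 | step 6 | 3,5-bis(benzyloxy)-2-formylphenyl acetate | CC(=O)Oc1cc(OCc2ccccc2)cc(OCc2ccccc2)c1C=O
F3 | step 6 | 2-acetoxy-4,6-bis(benzyloxy)benzoic acid | CC(=O)Oc1cc(OCc2ccccc2)cc(OCc2ccccc2)c1C(=O)O
F4 | step 6 | 2-acetoxy-4,6-bis(benzyloxy)benzoyl chloride | CC(=O)Oc1cc(OCc2ccccc2)cc(OCc2ccccc2)c1C(Cl)=O
F5 | step 6 | O-acetate of hydroxychalcone 9, 2-{(E)-2-[(2R,3R)-5,7-bis(benzyloxy)-2-[3,4-bis(benzyloxy)phenyl]-3-hydroxy-4-oxochroman-8-yl]-3-[3,4-bis(benzyloxy)phenyl]acryloyl}-3,5-bis(benzyloxy)phenyl acetate | CC(=O)Oc1cc(OCc2ccccc2)cc(OCc2ccccc2)c1C(=O)/C(=C/c1ccc(OCc2ccccc2)c(OCc2ccccc2)c1)c1c(OCc2ccccc2)cc(OCc2ccccc2)c2c1O[C@H](c1ccc(OCc3ccccc3)c(OCc3ccccc3)c1)[C@@H](O)C2=O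
F6 | step 2 | 1-[2,4-bis(benzyloxy)-6-hydroxyphenyl]ethanone (purchased starting material of the fallback) | CC(=O)c1c(O)cc(OCc2ccccc2)cc1OCc1ccccc1
F7 | step 2 | 1-[4,6-bis(benzyloxy)-2-hydroxy-3-iodophenyl]ethanone | CC(=O)c1c(O)c(I)c(OCc2ccccc2)cc1OCc1ccccc1
F8 | step 2 | 1-[4,6-bis(benzyloxy)-3-iodo-2-(methoxymethoxy)phenyl]ethanone | COCOc1c(I)c(OCc2ccccc2)cc(OCc2ccccc2)c1C(C)=O
F9 | step 2 | (E)-1-[4,6-bis(benzyloxy)-3-iodo-2-(methoxymethoxy)phenyl]-3-[3,4-bis(benzyloxy)phenyl]prop-2-en-1-one | COCOc1c(I)c(OCc2ccccc2)cc(OCc2ccccc2)c1C(=O)/C=C/c1ccc(OCc2ccccc2)c(OCc2ccccc2)c1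
F10 | step 2 | [4,6-bis(benzyloxy)-3-iodo-2-(methoxymethoxy)phenyl]{(2R,3S)-3-[3,4-bis(benzyloxy)phenyl]oxiran-2-yl}methanone | COCOc1c(I)c(OCc2ccccc2)cc(OCc2ccccc2)c1C(=O)[C@@H]1O[C@H]1c1ccc(OCc2ccccc2)c(OCc2ccccc2)c1
F0 | step 7 | none | none
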